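The chroman-4-one ring C and the 3-hydroxychroman-4-one ring C'' have the same O1–C2(aryl)–C3–C4–ring A framework; only C3 is a methylene in one and a carbinol in the other. Both are therefore traced to one kind of ring, a flav-3-ene, and the C3=C4 bond is the one disconnected. A twofold ring-closing metathesis makes both C3=C4 bonds and both pyran rings at once, on a substrate in which C2 and C2'' are already set as aryl ethers: the (S,S)-bis(1-arylallyl) ether of the 3',3'''-biaryl, each ring A bearing a vinyl group next to the ether oxygen. Dihydroxylation of one alkene, hydration of the other, oxidation at C4 and debenzylation finish the synthesis.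

Key step: step 10

Assumption: the (Sa,Sc,Sc) phosphoramidite is taken to deliver the (S)-configured branched aryl ether, the usual sense of induction of this ligand family with cinnamyl carbonates and heteroatom nucleophiles; if a single-arm test reaction shows the opposite sense, the enantiomeric ligand is used with no other change.

Locants: unprimed for the flavanone unit, double-primed for the dihydroflavonol unit; the biaryl bond joins C3' and C3'''.

Step 1
Reactants: 1 3-bromo-4-hydroxybenzaldehyde
Product: 2 4-(benzyloxy)-3-bromobenzaldehyde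
Conditions: BnBr, K2CO3, DMF, rt
Reagents that add atoms: benzyl bromide, BrCc1ccccc1
Why: Williamson etherification of the phenoxide with a benzylic bromide, to which the formyl group and the aryl bromide are inert.

Step 2
Reactants: 2 4-(benzyloxy)-3-bromobenzaldehyde
Product: 3 4-(benzyloxy)-3-(4,4,5,5-tetramethyl-1,3,2-dioxaborolan-2-yl)benzaldehyde
Conditions: B2pin2 (1.2 equiv), PdCl2(dppf) (3 mol%), KOAc (3 equiv), dioxane, 85 °C
Reagents that add atoms: bis(pinacolato)diboron, CC1(C)OB(OC1(C)C)B1OC(C)(C)C(C)(C)O1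
Why: Miyaura borylation, in which zerovalent palladium inserts into the aryl C–Br bond and acetate-assisted transmetalation with the diboron gives the pinacol boronate, the weak base KOAc being too mild to make the product couple with unreacted bromide or to touch the formyl group.

Step 3
Reactants: 2 4-(benzyloxy)-3-bromobenzaldehyde; 3 4-(benzyloxy)-3-(4,4,5,5-tetramethyl-1,3,2-dioxaborolan-2-yl)benzaldehyde
Product: 4 6,6'-bis(benzyloxy)biphenyl-3,3'-dicarbaldehyde
Conditions: PdCl2(dppf) (5 mol%), 2 M aq. K2CO3, dioxane, 90 °C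
Reagents that add atoms: none
Why: Suzuki–Miyaura cross-coupling of the aryl bromide with the boronate made from the same bromide joins the two carbons ortho to the benzyloxy groups and gives the symmetrical biaryl, formyl and benzyloxy groups being tolerated.

Step 4
Reactants: 4 6,6'-bis(benzyloxy)biphenyl-3,3'-dicarbaldehyde; 5 triethyl phosphonoacetate
Product: 6 diethyl (2E,2'E)-3,3'-[6,6'-bis(benzyloxy)biphenyl-3,3'-diyl]bis(prop-2-enoate)
Conditions: 5 (2.4 equiv), NaH (2.4 equiv), THF, 0 °C to rt
Reagents that add atoms: none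
Why: Twofold Horner–Wadsworth–Emmons olefination of non-enolisable aryl aldehydes with a stabilised phosphonate anion, which gives the (E)-acrylates.

Step 5
Reactants: 6 diethyl (2E,2'E)-3,3'-[6,6'-bis(benzyloxy)biphenyl-3,3'-diyl]bis(prop-2-enoate)
Product: 7 (2E,2'E)-3,3'-[6,6'-bis(benzyloxy)biphenyl-3,3'-diyl]bis(prop-2-en-1-ol)
Conditions: i-Bu2AlH (DIBAL-H, 5 equiv), CH2Cl2, −78 to 0 °C; aq. potassium sodium tartrate work-up
Reagents that add atoms: none
Why: Reduction of the conjugated esters by i-Bu2AlH through 1,2-addition to the allylic alcohols, which leaves the alkenes and the benzyl ethers untouched.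

Step 6
Reactants: 7 (2E,2'E)-3,3'-[6,6'-bis(benzyloxy)biphenyl-3,3'-diyl]bis(prop-2-en-1-ol)
Product: 8 bis(methyl carbonate) of diol 7
Conditions: ClCO2Me (3 equiv), pyridine, CH2Cl2, 0 °C
Reagents that add atoms: methyl chloroformate, COC(=O)Cl
Why: O-acylation of the primary allylic alcohols with a chloroformate gives the linear cinnamyl carbonates that serve as leaving groups for iridium.

Step 7
Reactants: 9 2,4,6-trihydroxybenzaldehyde
Product: 10 2,4-bis(benzyloxy)-6-hydroxybenzaldehyde
Conditions: BnBr (2.05 equiv), K2CO3, DMF, rt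
Reagents that add atoms: benzyl bromide, BrCc1ccccc1
Why: Williamson etherification that stops at the dibenzyl ether because the remaining ortho hydroxyl is locked in a hydrogen bond to the formyl group and is the least nucleophilic.

Step 8
Reactants: 10 2,4-bis(benzyloxy)-6-hydroxybenzaldehyde
Product: 11 3,5-bis(benzyloxy)-2-ethenylphenol
Conditions: Ph3PCH3Br (2.5 equiv), KOt-Bu (2.5 equiv), THF, 0 °C to rt; used at once, kept cold and acid-free
Reagents that add atoms: methyltriphenylphosphonium bromide, C[P+](c1ccccc1)(c1ccccc1)c1ccccc1.[Br-]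
Why: Wittig methylenation with excess non-stabilised ylide, the first equivalent forming the phenoxide and the second converting the formyl group into the vinyl group, so that the ring A alkene is in place before any stereocentre exists.

Step 9
Reactants: 8 bis(methyl carbonate) of diol 7; 11 3,5-bis(benzyloxy)-2-ethenylphenol
Product: 12 (S,S)-bis(1-arylallyl) ether: 6,6'-bis(benzyloxy)biphenyl carrying at C3 and C3' an (S)-CH(CH=CH2)–O–[3,5-bis(benzyloxy)-2-ethenylphenyl] group
Conditions: 11 (2.4 equiv), n-BuLi (2.4 equiv), THF, −78 to 0 °C; then 8, [Ir(cod)Cl]2 (4 mol%), (Sa,Sc,Sc)-BINOL N,N-bis(1-phenylethyl)phosphoramidite (8 mol%, pre-activated with n-PrNH2), THF, 50 °C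
Reagents that add atoms: none
Why: Iridium-catalysed asymmetric allylic etherification of cinnamyl carbonates by an aryloxide, in which the aryloxide attacks the aryl-substituted terminus of the allyl iridium complex and the cyclometalated phosphoramidite catalyst fixes the face of attack, so both C–O stereocentres are set as (S) under catalyst control and the minor meso isomer is removed by chromatography.

Step 10
Reactants: 12 (S,S)-bis(1-arylallyl) ether
Product: 13 (2S,2''S)-2,2''-[6,6'-bis(benzyloxy)biphenyl-3,3'-diyl]bis[5,7-bis(benzyloxy)-2H-chromene] (hexa-O-benzyl bis-flav-3-ene)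
Conditions: second-generation Grubbs catalyst RuCl2(=CHPh)(H2IMes)(PCy3) (10 mol%), 1,4-benzoquinone (20 mol%), CH2Cl2 (0.003 M), 40 °C, argon sweep
Reagents that add atoms: none
Why: Olefin metathesis by the Chauvin mechanism: the ruthenium benzylidene exchanges onto the terminal alkene of a 1-arylallyl arm, the new alkylidene adds across the neighbouring ring A vinyl group to a ruthenacyclobutane, and cycloreversion releases the C3=C4 bond and Ru=CH2, with ethylene as the only other product. The closest known reaction is ring-closing metathesis of 2-vinylaryl allyl ethers to 2H-chromenes, run here on both arms of one molecule. Each pyran ring closes as a six-membered ring, because the two alkene carbons that are joined are the ends of the chain C3–C2–O1–C8a–C4a–C4. No stereocentre is formed and no bond to C2 or C2'' is broken, so the configuration from step 9 is carried through. The step needs closure within each arm to win over intermolecular metathesis and over migration of the allyl double bond: high dilution and the favoured ring size secure the first (closure between the two arms would need a strained ten-membered ring across the meta-linked biaryl), and benzoquinone intercepts the ruthenium hydrides that cause the second.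

Step 11
Reactants: 13 hexa-O-benzyl bis-flav-3-ene
Product: 14 (2R,3S,4S)-5,7-bis(benzyloxy)-2-{6,6'-bis(benzyloxy)-3'-[(2S)-5,7-bis(benzyloxy)-2H-chromen-2-yl]biphenyl-3-yl}chromane-3,4-diol
Conditions: K2OsO2(OH)4 (2 mol%), NMO (1.0 equiv), acetone/H2O 10:1, 0 °C; stopped near half conversion, recovered 13 recycled
Reagents that add atoms: N-methylmorpholine N-oxide, C[N+]1([O-])CCOCC1; water, O
Why: Catalytic OsO4 syn-dihydroxylation on the face of the C3''=C4'' bond opposite the C2'' aryl group gives the 2,3-trans-3,4-cis diol under substrate control, while one equivalent of oxidant on two equivalent alkenes gives a statistical mixture from which the mono-diol is separated by its polarity.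

Step 12
Reactants: 14 mono-diol
Product: 15 (2R,3S,4S)-5,7-bis(benzyloxy)-2-{6,6'-bis(benzyloxy)-3'-[(2S,4RS)-5,7-bis(benzyloxy)-4-hydroxychroman-2-yl]biphenyl-3-yl}chromane-3,4-diol
Conditions: Mn(dpm)3 (10 mol%), PhSiH3 (2.5 equiv), O2 (1 atm), i-PrOH/CH2Cl2, 0 °C to rt
Reagents that add atoms: dioxygen, O=O
Why: Mukaiyama hydration, in which hydrogen-atom transfer to C3 gives the C4 benzylic radical stabilised by ring A that is trapped by dioxygen and reduced to the carbinol, the C4 epimers (and any C4 ketone) converging in step 13.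

Step 13
Reactants: 15 triol
Product: 16 (2S)-5,7-bis(benzyloxy)-2-{6,6'-bis(benzyloxy)-3'-[(2R,3R)-5,7-bis(benzyloxy)-3-hydroxy-4-oxochroman-2-yl]biphenyl-3-yl}chroman-4-one
Conditions: DDQ (2.2 equiv), CH2Cl2/pH 7 phosphate buffer 10:1, 0 °C to rt
Reagents that add atoms: none
Why: DDQ dehydrogenation of electron-rich benzylic carbinols by hydride abstraction, which takes place only at the two C4–H bonds next to the 5,7-dioxygenated rings A, so the non-benzylic C3'' hydroxyl, the benzyl ethers and the C2, C2'' and C3'' configurations are left as they are.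

Step 14
Reactants: 16 hexa-O-benzyl biflavonoid
Product: 17 (2S)-2-{6,6'-dihydroxy-3'-[(2R,3R)-3,5,7-trihydroxy-4-oxochroman-2-yl]biphenyl-3-yl}-5,7-dihydroxychroman-4-one (CNP0201582.1)
Conditions: H2 (1 atm), Pd(OH)2/C, THF/MeOH, rt
Reagents that add atoms: none
Why: Catalytic hydrogenolysis of the six aryl benzyl ethers under neutral conditions, which spares the hydrogen-bonded aryl ketones and avoids the base that would epimerise C2 through ring opening.

Compound list
1 | 3-bromo-4-hydroxybenzaldehyde | O=Cc1ccc(O)c(Br)c1 | starting material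
2 | 4-(benzyloxy)-3-bromobenzaldehyde | O=Cc1ccc(OCc2ccccc2)c(Br)c1 | intermediate
3 | 4-(benzyloxy)-3-(4,4,5,5-tetramethyl-1,3,2-dioxaborolan-2-yl)benzaldehyde | O=Cc1ccc(OCc2ccccc2)c(B2OC(C)(C)C(C)(C)O2)c1 | intermediate
4 | 6,6'-bis(benzyloxy)biphenyl-3,3'-dicarbaldehyde | O=Cc1ccc(OCc2ccccc2)c(c1)-c1cc(C=O)ccc1OCc1ccccc1 | intermediate
5 | triethyl phosphonoacetate | CCOC(=O)CP(=O)(OCC)OCC | starting material
6 | diethyl (2E,2'E)-3,3'-[6,6'-bis(benzyloxy)biphenyl-3,3'-diyl]bis(prop-2-enoate) | CCOC(=O)/C=C/c1ccc(OCc2ccccc2)c(c1)-c1cc(/C=C/C(=O)OCC)ccc1OCc1ccccc1 | intermediate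
7 | (2E,2'E)-3,3'-[6,6'-bis(benzyloxy)biphenyl-3,3'-diyl]bis(prop-2-en-1-ol) | OC/C=C/c1ccc(OCc2ccccc2)c(c1)-c1cc(/C=C/CO)ccc1OCc1ccccc1 | intermediate
8 | bis(methyl carbonate) of diol 7 | COC(=O)OC/C=C/c1ccc(OCc2ccccc2)c(c1)-c1cc(/C=C/COC(=O)OC)ccc1OCc1ccccc1 | intermediate
9 | 2,4,6-trihydroxybenzaldehyde | O=Cc1c(O)cc(O)cc1O | starting material
10 | 2,4-bis(benzyloxy)-6-hydroxybenzaldehyde | O=Cc1c(O)cc(OCc2ccccc2)cc1OCc1ccccc1 | intermediate
11 | 3,5-bis(benzyloxy)-2-ethenylphenol | C=Cc1c(O)cc(OCc2ccccc2)cc1OCc1ccccc1 | intermediate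
12 | (S,S)-bis(1-arylallyl) ether of 11 on the 6,6'-bis(benzyloxy)biphenyl-3,3'-diyl core | C=C[C@@H](c1ccc(OCc2ccccc2)c(c1)-c1cc(ccc1OCc1ccccc1)[C@H](C=C)Oc1cc(OCc2ccccc2)cc(OCc2ccccc2)c1C=C)Oc1cc(OCc2ccccc2)cc(OCc2ccccc2)c1C=C | intermediate
13 | (2S,2''S)-hexa-O-benzyl 3',3'''-bis(flav-3-ene) | C1=C[C@@H](c2ccc(OCc3ccccc3)c(c2)-c2cc(ccc2OCc2ccccc2)[C@@H]2C=Cc3c(OCc4ccccc4)cc(OCc4ccccc4)cc3O2)Oc2cc(OCc3ccccc3)cc(OCc3ccccc3)c21 | intermediate
14 | (2S)-flav-3-ene / (2''R,3''S,4''S)-flavan-3,4-diol, hexa-O-benzyl | C1=C[C@@H](c2ccc(OCc3ccccc3)c(c2)-c2cc(ccc2OCc2ccccc2)[C@H]2Oc3cc(OCc4ccccc4)cc(OCc4ccccc4)c3[C@H](O)[C@@H]2O)Oc2cc(OCc3ccccc3)cc(OCc3ccccc3)c21 | intermediate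
15 | (2S,4RS)-flavan-4-ol / (2''R,3''S,4''S)-flavan-3,4-diol, hexa-O-benzyl (C4 epimers) | OC1C[C@@H](c2ccc(OCc3ccccc3)c(c2)-c2cc(ccc2OCc2ccccc2)[C@H]2Oc3cc(OCc4ccccc4)cc(OCc4ccccc4)c3[C@H](O)[C@@H]2O)Oc2cc(OCc3ccccc3)cc(OCc3ccccc3)c21 | intermediate
16 | (2S)-flavanone / (2''R,3''R)-dihydroflavonol, hexa-O-benzyl | O=C1C[C@@H](c2ccc(OCc3ccccc3)c(c2)-c2cc(ccc2OCc2ccccc2)[C@H]2Oc3cc(OCc4ccccc4)cc(OCc4ccccc4)c3C(=O)[C@@H]2O)Oc2cc(OCc3ccccc3)cc(OCc3ccccc3)c21 | intermediate
17 | (2S)-2-{6,6'-dihydroxy-3'-[(2R,3R)-3,5,7-trihydroxy-4-oxochroman-2-yl]biphenyl-3-yl}-5,7-dihydroxychroman-4-one | O=C1C[C@@H](c2ccc(O)c(-c3cc([C@H]4Oc5cc(O)cc(O)c5C(=O)[C@@H]4O)ccc3O)c2)Oc2cc(O)cc(O)c21 | target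

Total step count: 14. Longest linear sequence: 12 steps (steps 1–6 and 9–14, from 1 to 17); the ring A branch (steps 7 and 8) joins at step 9.

Steps most likely to fail

Step 10. Closure onto the twisted, doubly ortho-substituted styrene may be slow, so the second ring may not close while intermolecular metathesis and ruthenium-hydride migration of the allyl double bond, which destroys C2, take over. The fallback closes the pyran rings without metathesis, by forming C4–C4a instead of C3=C4; it sets out from dialdehyde 4 and comes back at bis-flavene 13. Addition of ethynylmagnesium bromide (THF, 0 °C) to 4 should give the bis(propargylic alcohol) F1 as a mixture of stereoisomers, and acetylation (Ac2O, Et3N, DMAP, CH2Cl2) should give the diacetate F2. Copper-catalysed enantioselective propargylic etherification of F2 ((CuOTf)2·C6H6, chiral pybox ligand, i-Pr2NEt, non-nucleophilic solvent, low temperature) with commercial 3,5-bis(benzyloxy)phenol (Oc1cc(OCc2ccccc2)cc(OCc2ccccc2)c1) runs through a copper allenylidene and is enantioconvergent, so it should give the (S,S)-bis(aryl propargyl ether) F3. Gold-catalysed 6-endo hydroarylation (Ph3PAuNTf2, CH2Cl2, rt) of each alkyne by the symmetric ring A, whose two ortho positions are equivalent, should then give 13 with C2 untouched.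

Step 9. The second substitution is slower than the first, and during it the electron-rich product ether may re-ionise on iridium, which erodes the branched-to-linear ratio and the enantiopurity; the vinylphenoxide may also react at carbon or hold the catalyst through its alkene. The fallback carries the ring A alkene through the etherification as a formyl group; it sets out from bis-carbonate 8 and aldehyde 10 and comes back at precursor 12. The sodium salt of 10 (NaH, THF) is an O-selective, non-chelating aryloxide, though less nucleophilic, and with [Ir(cod)Cl]2 and the same phosphoramidite it should give the (S,S)-bis(2-formylaryl) ether F4. Twofold Wittig methylenation of the non-enolisable aldehydes (Ph3PCH3Br, KOt-Bu, THF, 0 °C) should then give 12, and step 8 is not needed.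

Step 13. The 3'',4''-diol may be oxidised past the ketol to the flavonol, or the acid-labile C4 carbinols may ionise under the acidic hydroquinone before they are oxidised. The fallback masks the C3'' hydroxyl so that an unselective oxidant can be used; it sets out from diol 14 and comes back at 16. Silylation of 14 (TBSCl, imidazole, DMF, 0 °C) should take place at the equatorial C3'' hydroxyl, since the pseudo-axial C4'' hydroxyl is shielded by the peri 5''-benzyloxy group, and give the 3''-O-silyl ether F5. Hydration as in step 12 should give the diol F6 as C4 epimers, and Dess–Martin periodinane (NaHCO3, CH2Cl2) should oxidise both C4 carbinols to the diketone F7. HF·pyridine (THF, 0 °C) should then remove the silyl group without base and give 16.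

Further compounds
F1 | step 10 | 1,1'-[6,6'-bis(benzyloxy)biphenyl-3,3'-diyl]bis(prop-2-yn-1-ol), stereoisomer mixture | C#CC(O)c1ccc(OCc2ccccc2)c(c1)-c1cc(ccc1OCc1ccccc1)C(O)C#C
F2 | step 10 | diacetate of F1 | C#CC(OC(C)=O)c1ccc(OCc2ccccc2)c(c1)-c1cc(ccc1OCc1ccccc1)C(OC(C)=O)C#C
F3 | step 10 | (S,S)-bis[3,5-bis(benzyloxy)phenyl 1-arylprop-2-ynyl] ether on the 6,6'-bis(benzyloxy)biphenyl-3,3'-diyl core | C#C[C@@H](c1ccc(OCc2ccccc2)c(c1)-c1cc(ccc1OCc1ccccc1)[C@H](C#C)Oc1cc(OCc2ccccc2)cc(OCc2ccccc2)c1)Oc1cc(OCc2ccccc2)cc(OCc2ccccc2)c1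
F4 | step 9 | (S,S)-bis(1-arylallyl) ether of aldehyde 10 (bis(2-formylaryl) ether) | C=C[C@@H](c1ccc(OCc2ccccc2)c(c1)-c1cc(ccc1OCc1ccccc1)[C@H](C=C)Oc1cc(OCc2ccccc2)cc(OCc2ccccc2)c1C=O)Oc1cc(OCc2ccccc2)cc(OCc2ccccc2)c1C=O
F5 | step 13 | 3''-O-(tert-butyldimethylsilyl) ether of 14 | C1=C[C@@H](c2ccc(OCc3ccccc3)c(c2)-c2cc(ccc2OCc2ccccc2)[C@H]2Oc3cc(OCc4ccccc4)cc(OCc4ccccc4)c3[C@H](O)[C@@H]2O[Si](C)(C)C(C)(C)C)Oc2cc(OCc3ccccc3)cc(OCc3ccccc3)c21
F6 | step 13 | 3''-O-(tert-butyldimethylsilyl) ether of 15 (C4 epimers) | OC1C[C@@H](c2ccc(OCc3ccccc3)c(c2)-c2cc(ccc2OCc2ccccc2)[C@H]2Oc3cc(OCc4ccccc4)cc(OCc4ccccc4)c3[C@H](O)[C@@H]2O[Si](C)(C)C(C)(C)C)Oc2cc(OCc3ccccc3)cc(OCc3ccccc3)c21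
F7 | step 13 | 3''-O-(tert-butyldimethylsilyl) ether of 16 | O=C1C[C@@H](c2ccc(OCc3ccccc3)c(c2)-c2cc(ccc2OCc2ccccc2)[C@H]2Oc3cc(OCc4ccccc4)cc(OCc4ccccc4)c3C(=O)[C@@H]2O[Si](C)(C)C(C)(C)C)Oc2cc(OCc3ccccc3)cc(OCc3ccccc3)c21
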